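**Assumption:** Kanzonol E (1) has no stereocenter, because the CMe2 carbon of the chromene carries two identical methyls. The "single enantiomer" requirement is therefore trivially met and no enantiocontrol is needed.

## Retrosynthetic overview
1. The target (1) is a 7-hydroxy-6-prenylflavone. The pyranone C-ring comes from acid cyclodehydration of a 1,3-diketone made by Baker–Venkataraman rearrangement, with the 7-OH masked as a 2-pyrimidyl ether.
2. The C6 prenyl group is installed by a proposed new C–H prenylation. The pyrimidyloxy group directs Rh(III) to the less hindered ortho site of a resacetophenone, using a tertiary allylic carbonate as the prenyl donor.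
3. The B-ring 2,2-dimethylchromene is built first, from methyl 4-hydroxybenzoate and prenal, so no prenylphenol or acid-labile pyran is exposed to harsh conditions.
4. Ring order: B-ring pyran, then A-ring C6 prenylation, then ester and Baker–Venkataraman, then C-ring pyranone, then unmasking of 7-OH.

## Route

**Step 1**
Reactants: 2 methyl 4-hydroxybenzoate; 3 3-methylbut-2-enal (prenal)
Product: 4 methyl 2,2-dimethyl-2H-chromene-6-carboxylate
Conditions: 3 (3 equiv), ethylenediamine diacetate (10 mol%), xylene, reflux, Dean–Stark
Reagents that add atoms: none beyond the numbered reactants (prenal supplies the C5 pyran unit)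
Why: Phenol ortho-formylation-type condensation with the enal followed by 6π-oxa-electrocyclization gives the 2,2-dimethylchromene (Kabbe/Bigi-type chromene annulation). Para is blocked, so the only ortho site is used, and no stereocenter forms.

**Step 2**
Reactants: 4
Product: 5 2,2-dimethyl-2H-chromene-6-carboxylic acid
Conditions: LiOH·H2O, THF/MeOH/H2O, rt; then aqueous citric acid
Reagents that add atoms: water, O
Why: Simple ester saponification. The chromene C=C and the aryl ether are inert to base.

**Step 3**
Reactants: 6 2',4'-dihydroxyacetophenone; 7 2-chloropyrimidine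
Product: 8 1-[2-hydroxy-4-(pyrimidin-2-yloxy)phenyl]ethanone
Conditions: 7 (1.05 equiv), K2CO3, DMF, 60 °C
Reagents that add atoms: none beyond the numbered reactants (pyrimidinyl comes from 7)
Why: SNAr occurs at the more acidic 4-OH, while the 2-OH is locked in a hydrogen bond to the ketone. The product carries a strongly coordinating N-directing group that also protects the 7-O of the future flavone.

**Step 4**
Reactants: 9 2-methylbut-3-en-2-ol; 10 methyl chloroformate
Product: 11 2-methylbut-3-en-2-yl methyl carbonate
Conditions: n-BuLi, THF, −78 °C; then 10, −78 → 0 °C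
Reagents that add atoms: methyl chloroformate, COC(=O)Cl (supplies CO2Me)
Why: O-acylation of the lithium tert-alkoxide gives the prenyl-donor carbonate. The terminal vinyl group and tertiary leaving group are needed for the linear-prenyl outcome of Step 5.

**Step 5**
Reactants: 8; 11
Product: 12 1-[2-hydroxy-5-(3-methylbut-2-en-1-yl)-4-(pyrimidin-2-yloxy)phenyl]ethanone
Conditions: 11 (2.5 equiv), [Cp*RhCl2]2 (4 mol%), AgSbF6 (16 mol%), PivOH (30 mol%), DCE, 80 °C, 16 h
Reagents that add atoms: 2-methylbut-3-en-2-yl methyl carbonate, C=CC(C)(C)OC(=O)OC (supplies the C5H9 prenyl group)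
Why: Proposed new method: pyrimidyloxy-directed Cp*Rh(III) C–H prenylation of a resorcinol-type aryl ether. N-coordination and CMD rhodation occur at C5, because C3 is flanked by the 2-OH and the OAr group. The aryl–Rh then inserts the terminal vinyl group of the tertiary carbonate (Ar to CH2, Rh to the internal CH), and β-O elimination expels the carbonate to give Ar–CH2–CH=CMe2. Prenyl therefore forms linearly rather than as the reverse 1,1-dimethylallyl isomer. The closest known reaction is Cp*Rh(III)/Co(III) directed C–H allylation with allyl carbonates by insertion/β-O elimination, which is here extended to a tertiary vinyl carbonate as a prenyl surrogate on an O-pyrimidyl resorcinol ketone. The reaction is redox-neutral and forms no stereocenter.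

**Step 6**
Reactants: 12; 5
Product: 13 2-acetyl-4-(3-methylbut-2-en-1-yl)-5-(pyrimidin-2-yloxy)phenyl 2,2-dimethyl-2H-chromene-6-carboxylate
Conditions: 5 (1.2 equiv), EDCI·HCl, DMAP, CH2Cl2, 0 °C → rt
Reagents that add atoms: none beyond the numbered reactants
Why: Steglich esterification of the chelated 2-OH. This avoids acid chloride and HCl, which could attack the chromene.

**Step 7**
Reactants: 13
Product: 14 1-[2-hydroxy-5-(3-methylbut-2-en-1-yl)-4-(pyrimidin-2-yloxy)phenyl]-3-(2,2-dimethyl-2H-chromen-6-yl)propane-1,3-dione
Conditions: LiHMDS (3 equiv), THF, −78 → 0 °C; then aqueous NH4Cl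
Reagents that add atoms: none
Why: Baker–Venkataraman rearrangement. The acetyl enolate attacks the ester through a six-membered transition state. A non-nucleophilic amide base is used so the pyrimidyl ether is not cleaved by SNAr.

**Step 8**
Reactants: 14
Product: 15 7-(pyrimidin-2-yloxy)-6-prenyl-3',4'-(2,2-dimethylpyrano)flavone, i.e. 2-(2,2-dimethyl-2H-chromen-6-yl)-6-(3-methylbut-2-en-1-yl)-7-(pyrimidin-2-yloxy)-4H-chromen-4-one
Conditions: p-TsOH·H2O (0.3 equiv), toluene, 80 °C, 3 h
Reagents that add atoms: none
Why: Acid-catalysed cyclodehydration of the o-hydroxyaryl 1,3-diketone (phenol attacks the enolized ketone, then dehydration) closes the γ-pyranone. The 7-O is capped, so no free o-prenylphenol is present to cyclize under acid.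

**Step 9**
Reactants: 15
Product: 1 Kanzonol E
Conditions: NaOEt (4 equiv), EtOH/THF 1:1, 70 °C, 4 h; then aqueous NH4Cl to pH 6
Reagents that add atoms: none (EtO⁻ leaves as 2-ethoxypyrimidine; the phenol H comes from workup)
Why: SNAr at pyrimidine C2 releases the well-stabilized 7-flavonolate, which is protonated on workup. The prenyl group, chromene and flavone survive.

## Compound list
1 | Kanzonol E | CC(C)=CCc1cc2c(=O)cc(-c3ccc4c(c3)C=CC(C)(C)O4)oc2cc1O | target
2 | methyl 4-hydroxybenzoate | COC(=O)c1ccc(O)cc1 | starting material
3 | 3-methylbut-2-enal (prenal) | CC(C)=CC=O | starting material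
4 | methyl 2,2-dimethyl-2H-chromene-6-carboxylate | COC(=O)c1ccc2OC(C)(C)C=Cc2c1 | intermediate
5 | 2,2-dimethyl-2H-chromene-6-carboxylic acid | OC(=O)c1ccc2OC(C)(C)C=Cc2c1 | intermediate
6 | 2',4'-dihydroxyacetophenone | CC(=O)c1ccc(O)cc1O | starting material
7 | 2-chloropyrimidine | Clc1ncccn1 | starting material
8 | 1-[2-hydroxy-4-(pyrimidin-2-yloxy)phenyl]ethanone | CC(=O)c1ccc(Oc2ncccn2)cc1O | intermediate
9 | 2-methylbut-3-en-2-ol | C=CC(C)(C)O | starting material
10 | methyl chloroformate | COC(=O)Cl | starting material
11 | 2-methylbut-3-en-2-yl methyl carbonate | C=CC(C)(C)OC(=O)OC | intermediate (reagent)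
12 | 1-[2-hydroxy-5-prenyl-4-(pyrimidin-2-yloxy)phenyl]ethanone | CC(=O)c1cc(CC=C(C)C)c(Oc2ncccn2)cc1O | intermediate
13 | 2-acetyl-4-prenyl-5-(pyrimidin-2-yloxy)phenyl 2,2-dimethylchromene-6-carboxylate | CC(=O)c1cc(CC=C(C)C)c(Oc2ncccn2)cc1OC(=O)c1ccc2OC(C)(C)C=Cc2c1 | intermediate
14 | 1,3-diketone (Baker–Venkataraman product) | CC(C)=CCc1cc(C(=O)CC(=O)c2ccc3OC(C)(C)C=Cc3c2)c(O)cc1Oc1ncccn1 | intermediate
15 | 7-O-pyrimidyl Kanzonol E | CC(C)=CCc1cc2c(=O)cc(-c3ccc4OC(C)(C)C=Cc4c3)oc2cc1Oc1ncccn1 | intermediate

**Total steps:** 9 (counting the carbonate preparation in Step 4).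
**Longest linear sequence:** 6 steps (Steps 3, 5, 6, 7, 8, 9).

**Three steps most likely to fail**
1. **Step 5 (proposed new C–H prenylation).** Risks are competing acetyl-directed C6–H activation, O-allylation of the free 2-OH, or Heck-type β-H elimination. Fallback, using known chemistry: iodinate 8 at C5 with NIS (as in the known bromination of paeonol at C5), then Stille coupling with prenyltributylstannane (Pd(PPh3)4, LiCl, DMF) to give 12.
2. **Step 8 (acid cyclodehydration).** The chromene or prenyl alkene could be protonated under acid. Fallback: neutral Mitsunobu-type cyclodehydration of 14 (PPh3, DIAD, THF, 0 °C → rt), which activates the enol oxygen without Brønsted acid.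
3. **Step 9 (pyrimidyl removal).** Ethoxide could attack flavone C2 and open the pyranone. Fallback: a different activation mode, N-methylation of the pyrimidine with MeOTf, which makes it a pyrimidinium leaving group. Mild aqueous K2CO3/MeOH then releases the phenol at rt without strongly nucleophilic alkoxide.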